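The plan cuts the exocyclic C3–C(=O) bond together with the adjoining acyl–oxygen bond. The C3 carboxyl hangs on sp2 carbon C3 of the C3=C4 double bond in ring B, the non-aromatic ring of the 1,2-dihydronaphthalene. C3 is therefore read as a former ketone carbon, and a 2-tetralone is armed for coupling by trapping its C4-side enolate as the triflate. One palladium-catalysed carbonylation joins this triflate, carbon monoxide and the benzyl-protected (S)-aryllactate, so the conjugated ester forms without a free or activated C3 acid. The precursor is the cis-(1S,2S) triflate with a tert-butyl ester at C1, dibenzyloxyphenyl ring C at C2 and benzyl ethers at C7 and C8.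

Key step: step 14

Numbering: C1–C4, C4a, C5–C8, C8a of the 1,2-dihydronaphthalene. Ring A is the fused aromatic ring, ring B is C1–C4/C4a/C8a, and ring C is the aryl group on C2.

Assumption: the Michael addition of step 5 is taken to give mainly the anti (2S,3R) adduct. Only the S centre (future C2) matters, because the other centre (future C1) is erased and reset in step 12, so its epimer would converge on the same compound 23.

Step 1
Reactants: 1 2,3-dihydroxybenzaldehyde
Product: 2 2,3-bis(benzyloxy)benzaldehyde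
Conditions: BnBr (2.4 equiv), K2CO3, DMF, 60 °C
Reagents that add atoms: benzyl bromide, BrCc1ccccc1
Why: Williamson ether synthesis, in which both phenoxides are alkylated by the reactive benzylic bromide while the aldehyde is inert to carbonate.

Step 2
Reactants: 2 2,3-bis(benzyloxy)benzaldehyde
Product: 3 (E)-1,2-bis(benzyloxy)-3-(2-nitrovinyl)benzene
Conditions: MeNO2, NH4OAc, AcOH, 100 °C
Reagents that add atoms: nitromethane, C[N+](=O)[O-]
Why: Henry condensation with dehydration in the same pot gives the conjugated nitroalkene with the thermodynamic E geometry, and its nitro-bearing carbon is the later C1 carboxyl carbon.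

Step 3
Reactants: 4 3,4-dihydroxyphenylacetic acid
Product: 6 3,4-bis(benzyloxy)phenylacetic acid, via benzyl ester 5 (not isolated)
Conditions: BnBr (3.5 equiv), K2CO3, DMF, 60 °C; then 2 M NaOH, THF/MeOH, 50 °C; HCl
Reagents that add atoms: benzyl bromide, BrCc1ccccc1; sodium hydroxide, [Na+].[OH-]
Why: Exhaustive Williamson benzylation followed by saponification of the only ester frees the acid and leaves the two aryl benzyl ethers untouched.

Step 4
Reactants: 6 3,4-bis(benzyloxy)phenylacetic acid; 7 (S)-4-benzyloxazolidin-2-one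
Product: 9 (S)-4-benzyl-3-{[3,4-bis(benzyloxy)phenyl]acetyl}oxazolidin-2-one, via mixed pivalic anhydride 8 (not isolated)
Conditions: PivCl, Et3N, THF, −20 °C; then 7, LiCl, rt
Reagents that add atoms: pivaloyl chloride, CC(C)(C)C(=O)Cl (kept only in intermediate 8)
Why: N-acylation through a mixed anhydride, whose hindered pivaloyl carbonyl steers attack to the arylacetyl carbonyl, attaches the chiral auxiliary without strong base.

Step 5
Reactants: 9 (S)-4-benzyl-3-{[3,4-bis(benzyloxy)phenyl]acetyl}oxazolidin-2-one; 3 (E)-1,2-bis(benzyloxy)-3-(2-nitrovinyl)benzene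
Product: 11 (S)-4-benzyl-3-{(2S,3R)-2-[3,4-bis(benzyloxy)phenyl]-3-[2,3-bis(benzyloxy)phenyl]-4-nitrobutanoyl}oxazolidin-2-one, via lithium Z-enolate 10 (not isolated)
Conditions: LiHMDS (1.05 equiv), THF, −78 °C; 3, −78 °C; AcOH quench
Reagents that add atoms: lithium hexamethyldisilazide, [Li+].C[Si](C)(C)[N-][Si](C)(C)C (lithium kept only in intermediate 10)
Why: Diastereoselective Michael addition of a chiral imide enolate to a nitroalkene, in which the benzyl group of the auxiliary blocks one face of the lithium-chelated Z-enolate so that bonding on the open face sets the future C2 as S, while the synclinal approach of Z-enolate and E-nitroalkene should favour the anti adduct (future C1 R).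

Step 6
Reactants: 11 nitro imide
Product: 12 (2R,3S)-4-[(S)-4-benzyl-2-oxooxazolidin-3-yl]-2-[2,3-bis(benzyloxy)phenyl]-3-[3,4-bis(benzyloxy)phenyl]-4-oxobutanoic acid
Conditions: NaNO2 (3 equiv), AcOH (10 equiv), DMSO, 35 °C
Reagents that add atoms: sodium nitrite, [Na+].[O-]N=O; water, O (together the oxygen source)
Why: Nitrite-mediated oxidation of a primary nitroalkane (nitrolic acid, nitrile oxide, hydroxamic acid) gives the carboxylic acid under weakly acidic conditions that should leave the imide, the benzyl ethers and both stereocentres alone.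

Step 7
Reactants: 12 imide acid
Product: 13 tert-butyl (2R,3S)-4-[(S)-4-benzyl-2-oxooxazolidin-3-yl]-2-[2,3-bis(benzyloxy)phenyl]-3-[3,4-bis(benzyloxy)phenyl]-4-oxobutanoate
Conditions: Cl3CC(=NH)OtBu (3 equiv), BF3·OEt2 (5 mol%), CH2Cl2/cyclohexane, rt
Reagents that add atoms: tert-butyl 2,2,2-trichloroacetimidate, CC(C)(C)OC(=N)C(Cl)(Cl)Cl
Why: Acid-catalysed O-alkylation of the acid by the trichloroacetimidate esterifies the hindered carboxyl at oxygen, so the acyl carbon is never activated.

Step 8
Reactants: 13 imide tert-butyl ester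
Product: 15 (2S,3R)-2-[3,4-bis(benzyloxy)phenyl]-3-[2,3-bis(benzyloxy)phenyl]-4-tert-butoxy-4-oxobutanoic acid, via peroxy acid 14 (not isolated)
Conditions: LiOH, 30% H2O2, THF/H2O, 0 °C; Na2SO3; cold 1 M HCl to pH 3
Reagents that add atoms: hydrogen peroxide, OO
Why: Hydroperoxide cleavage of an N-acyl oxazolidinone, in which the small, weakly basic but highly nucleophilic hydroperoxide anion attacks the exocyclic carbonyl at 0 °C, frees the C3 acid without enolising C2 and spares the tert-butyl ester.

Step 9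
Reactants: 15 succinic half-ester
Product: 17 tert-butyl (2R,3S)-2-[2,3-bis(benzyloxy)phenyl]-3-[3,4-bis(benzyloxy)phenyl]-5-diazo-4-oxopentanoate, via mixed carbonic anhydride 16 (not isolated)
Conditions: iBuOCOCl, N-methylmorpholine, THF, −20 °C; then CH2N2, Et2O, 0 °C
Reagents that add atoms: isobutyl chloroformate, CC(C)COC(=O)Cl (kept only in intermediate 16); diazomethane, C=[N+]=[N-]
Why: Acylation of diazomethane by a mixed carbonic anhydride (first stage of the Arndt–Eistert sequence), the standard protocol for succinic-type half tert-butyl esters, avoids both an acid chloride that would attack the neighbouring tert-butyl ester and a ketene that would erase C2.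

Step 10
Reactants: 17 diazomethyl ketone
Product: 19 tert-butyl (1R,2S)-7,8-bis(benzyloxy)-2-[3,4-bis(benzyloxy)phenyl]-3-oxo-1,2,3,4-tetrahydronaphthalene-1-carboxylate (trans), via azulenone 18 (not isolated)
Conditions: Rh2(OAc)4 (1 mol%), CH2Cl2 (5 mM), reflux, slow addition; then TFA (10 mol%), 0 °C
Reagents that add atoms: none
Why: Intramolecular Buchner reaction of a 1-diazo-4-arylbutan-2-one, in which the rhodium carbenoid adds to the C4a–C8a bond of ring A (its only free ortho site, para to the C7 ether) and trace acid reopens the cycloheptatriene to the aromatic 2-tetralone, all without base, so C1 and C2 are not touched.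

Step 11
Reactants: 19 trans 2-tetralone
Product: 21 tert-butyl (1R,2S)-7,8-bis(benzyloxy)-2-[3,4-bis(benzyloxy)phenyl]-3-(trifluoromethylsulfonyloxy)-1,2-dihydronaphthalene-1-carboxylate (trans), via potassium enolate 20 (not isolated)
Conditions: KHMDS (1.05 equiv), THF, −78 °C; N-(5-chloro-2-pyridyl)bis(trifluoromethanesulfonimide), −78 to −40 °C
Reagents that add atoms: N-(5-chloro-2-pyridyl)bis(trifluoromethanesulfonimide), O=S(=O)(N(c1ccc(Cl)cn1)S(=O)(=O)C(F)(F)F)C(F)(F)F; potassium hexamethyldisilazide, [K+].C[Si](C)(C)[N-][Si](C)(C)C (potassium kept only in intermediate 20)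
Why: Kinetic enolate O-sulfonylation, in which the unhindered C4 methylene, whose enolate is conjugated with ring A, is deprotonated faster than the tertiary C2–H or the ester α-H at C1, and trapping at low temperature fixes the C3=C4 enol triflate and ends the lability of C2.

Step 12
Reactants: 21 trans enol triflate
Product: 23 tert-butyl (1S,2S)-7,8-bis(benzyloxy)-2-[3,4-bis(benzyloxy)phenyl]-3-(trifluoromethylsulfonyloxy)-1,2-dihydronaphthalene-1-carboxylate (cis), via lithium ester enolate 22 (not isolated)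
Conditions: LDA (1.3 equiv), THF, −78 °C; 2,6-di-tert-butyl-4-methylphenol (3 equiv) in THF, −78 °C; then AcOH
Reagents that add atoms: lithium diisopropylamide, [Li+].CC(C)[N-]C(C)C (lithium kept only in intermediate 22)
Why: Deprotonation and kinetic protonation of an ester enolate, in which the C2 aryl group of nearly planar 22 stands pseudoaxial to escape allylic strain with the exocyclic enolate and the C3 triflate, so the bulky phenol delivers its proton to C1 from the opposite face, which places the ester on the aryl side and sets C1 as S (cis), and the phenoxide formed is too weak a base to re-equilibrate the product.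

Step 13
Reactants: 24 4-bromo-1,2-bis(benzyloxy)benzene; 25 methyl (S)-glycidate
Product: 27 methyl (S)-3-[3,4-bis(benzyloxy)phenyl]-2-hydroxypropanoate, via aryl Grignard reagent 26 (not isolated)
Conditions: Mg, THF, reflux; then CuI (10 mol%), 25, THF, −40 °C; aq. NH4Cl
Reagents that add atoms: magnesium, [Mg] (kept only in intermediate 26)
Why: Copper-catalysed Grignard opening of a terminal epoxide at its unsubstituted carbon outruns ester addition at −40 °C and does not involve the stereocentre, so the S configuration of the glycidate is carried unchanged into the lactate.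

Step 14
Reactants: 23 cis enol triflate; 27 methyl (S)-3-[3,4-bis(benzyloxy)phenyl]-2-hydroxypropanoate; 28 carbon monoxide
Product: 29 C3 (S)-lactate ester, C1 tert-butyl ester, (1S,2S), hexabenzyl ether
Conditions: Pd(OAc)2 (10 mol%), dppp (12 mol%), CO (1 atm), 27 (1.5 equiv), Et3N (2 equiv), DMAP (30 mol%), 4 Å MS, DMF, 50 °C
Reagents that add atoms: none
Why: Phosphine and amine reduce Pd(OAc)2 to zerovalent palladium, which inserts into the C3–OTf bond of 23; CO then migrates into the alkenyl–palladium bond, and alcohol 27, with DMAP as acyl carrier and Et3N as proton sink, cleaves the divalent acylpalladium species to release 29 and return the catalyst. The closest known reaction type is the palladium-catalysed alkoxycarbonylation of enol triflates with alcohols under one atmosphere of CO, and only the hindered secondary α-hydroxy ester used in small excess is unusual. No ring is closed and no stereocentre is created: C1 and C2 are spectators, and the lactate carbinol keeps its S configuration because only its O–H bond reacts. The step needs capture of the acyl group by the alcohol rather than by water or a hydride source, which molecular sieves, saturation with CO before heating and acyl transfer through DMAP should secure, helped by an alkenoyl group that has no α-hydrogen and so cannot decay to a ketene while it waits. The cis C1 centre should hold because a hindered tert-butyl arylacetate is far too weak a carbon acid for tertiary amines at 50 °C.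

Step 15
Reactants: 29 C1 tert-butyl ester
Product: 30 C1 carboxylic acid, (1S,2S), C3 (S)-lactate ester, hexabenzyl ether
Conditions: TFA/CH2Cl2 (1:4), 0 °C to rt
Reagents that add atoms: none
Why: Acidolysis of the tert-butyl ester by alkyl–oxygen cleavage (loss of isobutene) leaves the methyl and lactate esters and the aryl benzyl ethers intact, and with no base present the cis C1 centre is not at risk.

Step 16
Reactants: 30 C1 carboxylic acid; 27 methyl (S)-3-[3,4-bis(benzyloxy)phenyl]-2-hydroxypropanoate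
Product: 31 octabenzyl ether of the target, (1S,2S), C3 (S)-lactate and C1 (R)-lactate esters
Conditions: 27 (1.3 equiv), PPh3, DIAD, toluene, 0 °C to rt
Reagents that add atoms: none
Why: Mitsunobu esterification activates the alcohol and not the acid, so the carboxylate of 30 displaces the oxyphosphonium group of (S)-27 by SN2 inversion to give the R lactate ester, while C1 never passes through an activated acyl derivative that could enolise.

Step 17
Reactants: 31 octabenzyl ether
Product: 32 CNP0237075.1
Conditions: BCl3 (20 equiv), C6HMe5 (30 equiv), CH2Cl2, −78 °C; MeOH quench at −78 °C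
Reagents that add atoms: none
Why: Lewis-acid debenzylation with a non-basic cation scavenger, in which BCl3 ionises the aryl benzyl ethers at −78 °C and pentamethylbenzene traps the benzyl cations, spares the C3=C4 alkene that hydrogenolysis would endanger as well as the four esters and all stereocentres.

Compound list

1 | 2,3-dihydroxybenzaldehyde | O=Cc1cccc(O)c1O | starting material
2 | 2,3-bis(benzyloxy)benzaldehyde | O=Cc1cccc(OCc2ccccc2)c1OCc1ccccc1 | intermediate
3 | (E)-1,2-bis(benzyloxy)-3-(2-nitrovinyl)benzene | O=[N+]([O-])/C=C/c1cccc(OCc2ccccc2)c1OCc1ccccc1 | intermediate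
4 | 3,4-dihydroxyphenylacetic acid | OC(=O)Cc1ccc(O)c(O)c1 | starting material
5 | benzyl 3,4-bis(benzyloxy)phenylacetate | O=C(Cc1ccc(OCc2ccccc2)c(OCc2ccccc2)c1)OCc1ccccc1 | intermediate
6 | 3,4-bis(benzyloxy)phenylacetic acid | OC(=O)Cc1ccc(OCc2ccccc2)c(OCc2ccccc2)c1 | intermediate
7 | (S)-4-benzyloxazolidin-2-one | O=C1N[C@@H](Cc2ccccc2)CO1 | starting material
8 | 3,4-bis(benzyloxy)phenylacetic pivalic anhydride | CC(C)(C)C(=O)OC(=O)Cc1ccc(OCc2ccccc2)c(OCc2ccccc2)c1 | intermediate
9 | (S)-4-benzyl-3-{[3,4-bis(benzyloxy)phenyl]acetyl}oxazolidin-2-one | O=C1OC[C@H](Cc2ccccc2)N1C(=O)Cc1ccc(OCc2ccccc2)c(OCc2ccccc2)c1 | intermediate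
10 | lithium Z-enolate of 9 | [Li+].[O-]/C(=C\c1ccc(OCc2ccccc2)c(OCc2ccccc2)c1)N1[C@@H](Cc2ccccc2)COC1=O | intermediate
11 | (2S,3R)-4-nitrobutanoyl imide (anti Michael adduct) | O=C1OC[C@H](Cc2ccccc2)N1C(=O)[C@H](c1ccc(OCc2ccccc2)c(OCc2ccccc2)c1)[C@H](c1cccc(OCc2ccccc2)c1OCc1ccccc1)C[N+](=O)[O-] | intermediate
12 | (2R,3S)-imide acid | O=C1OC[C@H](Cc2ccccc2)N1C(=O)[C@H](c1ccc(OCc2ccccc2)c(OCc2ccccc2)c1)[C@H](c1cccc(OCc2ccccc2)c1OCc1ccccc1)C(=O)O | intermediate
13 | (2R,3S)-imide tert-butyl ester | O=C1OC[C@H](Cc2ccccc2)N1C(=O)[C@H](c1ccc(OCc2ccccc2)c(OCc2ccccc2)c1)[C@H](c1cccc(OCc2ccccc2)c1OCc1ccccc1)C(=O)OC(C)(C)C | intermediate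
14 | peroxy acid of 15 | OOC(=O)[C@H](c1ccc(OCc2ccccc2)c(OCc2ccccc2)c1)[C@H](c1cccc(OCc2ccccc2)c1OCc1ccccc1)C(=O)OC(C)(C)C | intermediate
15 | (2S,3R)-2,3-diarylsuccinic acid 4-tert-butyl ester | OC(=O)[C@H](c1ccc(OCc2ccccc2)c(OCc2ccccc2)c1)[C@H](c1cccc(OCc2ccccc2)c1OCc1ccccc1)C(=O)OC(C)(C)C | intermediate
16 | isobutyl carbonic anhydride of 15 | CC(C)COC(=O)OC(=O)[C@H](c1ccc(OCc2ccccc2)c(OCc2ccccc2)c1)[C@H](c1cccc(OCc2ccccc2)c1OCc1ccccc1)C(=O)OC(C)(C)C | intermediate
17 | tert-butyl (2R,3S)-2,3-diaryl-5-diazo-4-oxopentanoate | [N-]=[N+]=CC(=O)[C@H](c1ccc(OCc2ccccc2)c(OCc2ccccc2)c1)[C@H](c1cccc(OCc2ccccc2)c1OCc1ccccc1)C(=O)OC(C)(C)C | intermediate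
18 | bicyclo[5.3.0] trienone (azulenone) from carbenoid addition to C4a–C8a | O=C1C2C=CC=C(OCc3ccccc3)C(OCc3ccccc3)=C2[C@H](C(=O)OC(C)(C)C)[C@H]1c1ccc(OCc2ccccc2)c(OCc2ccccc2)c1 | intermediate
19 | trans-(1R,2S) 3-oxo-tetrahydronaphthalene-1-carboxylate (2-tetralone) | O=C1Cc2ccc(OCc3ccccc3)c(OCc3ccccc3)c2[C@H](C(=O)OC(C)(C)C)[C@H]1c1ccc(OCc2ccccc2)c(OCc2ccccc2)c1 | intermediate
20 | potassium C3=C4 enolate of 19 | [K+].[O-]C1=Cc2ccc(OCc3ccccc3)c(OCc3ccccc3)c2[C@H](C(=O)OC(C)(C)C)[C@H]1c1ccc(OCc2ccccc2)c(OCc2ccccc2)c1 | intermediate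
21 | trans-(1R,2S) C3 enol triflate | FC(F)(F)S(=O)(=O)OC1=Cc2ccc(OCc3ccccc3)c(OCc3ccccc3)c2[C@H](C(=O)OC(C)(C)C)[C@H]1c1ccc(OCc2ccccc2)c(OCc2ccccc2)c1 | intermediate
22 | lithium C1 ester enolate of 21 | [Li+].[O-]C(OC(C)(C)C)=C1c2c(OCc3ccccc3)c(OCc3ccccc3)ccc2C=C(OS(=O)(=O)C(F)(F)F)[C@@H]1c1ccc(OCc2ccccc2)c(OCc2ccccc2)c1 | intermediate
23 | cis-(1S,2S) C3 enol triflate, C1 tert-butyl ester | FC(F)(F)S(=O)(=O)OC1=Cc2ccc(OCc3ccccc3)c(OCc3ccccc3)c2[C@@H](C(=O)OC(C)(C)C)[C@H]1c1ccc(OCc2ccccc2)c(OCc2ccccc2)c1 | intermediate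
24 | 4-bromo-1,2-bis(benzyloxy)benzene | Brc1ccc(OCc2ccccc2)c(OCc2ccccc2)c1 | starting material
25 | methyl (S)-glycidate | COC(=O)[C@@H]1CO1 | starting material
26 | 3,4-bis(benzyloxy)phenylmagnesium bromide | Br[Mg]c1ccc(OCc2ccccc2)c(OCc2ccccc2)c1 | intermediate
27 | methyl (S)-3-[3,4-bis(benzyloxy)phenyl]-2-hydroxypropanoate | COC(=O)[C@H](Cc1ccc(OCc2ccccc2)c(OCc2ccccc2)c1)O | intermediate
28 | carbon monoxide | [C-]#[O+] | starting material
29 | C3 (S)-lactate ester, C1 tert-butyl ester, (1S,2S) | COC(=O)[C@H](Cc1ccc(OCc2ccccc2)c(OCc2ccccc2)c1)OC(=O)C1=Cc2ccc(OCc3ccccc3)c(OCc3ccccc3)c2[C@@H](C(=O)OC(C)(C)C)[C@H]1c1ccc(OCc2ccccc2)c(OCc2ccccc2)c1 | intermediate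
30 | C3 (S)-lactate ester, C1 acid, (1S,2S) | COC(=O)[C@H](Cc1ccc(OCc2ccccc2)c(OCc2ccccc2)c1)OC(=O)C1=Cc2ccc(OCc3ccccc3)c(OCc3ccccc3)c2[C@@H](C(=O)O)[C@H]1c1ccc(OCc2ccccc2)c(OCc2ccccc2)c1 | intermediate
31 | octabenzyl ether of the target | COC(=O)[C@H](Cc1ccc(OCc2ccccc2)c(OCc2ccccc2)c1)OC(=O)C1=Cc2ccc(OCc3ccccc3)c(OCc3ccccc3)c2[C@@H](C(=O)O[C@H](Cc2ccc(OCc3ccccc3)c(OCc3ccccc3)c2)C(=O)OC)[C@H]1c1ccc(OCc2ccccc2)c(OCc2ccccc2)c1 | intermediate
32 | CNP0237075.1 | COC(=O)[C@H](Cc1ccc(O)c(O)c1)OC(=O)C1=Cc2ccc(O)c(O)c2[C@@H](C(=O)O[C@H](Cc2ccc(O)c(O)c2)C(=O)OC)[C@H]1c1ccc(O)c(O)c1 | target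

Total step count: 17. Longest linear sequence: 14 steps (steps 1–2 or 3–4, then 5–12 and 14–17).

Steps most likely to fail

1. Step 14.
   - Capture of the acylpalladium species by the hindered secondary alcohol may be slow, so that hydrolysis or hydride reduction takes over, and long heating with amine could start to epimerise C1.
   - The fallback sets out from 23 and separates carbonylation from ester formation.
   - Hydroxycarbonylation (Pd(OAc)2, dppf, KOAc, CO, moist DMSO, 60 °C) gives the C3 carboxylic acid F1.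
   - F1 has no α-hydrogen, so it can be activated safely as its 2,4,6-trichlorobenzoyl mixed anhydride. Yamaguchi esterification with 27 (Et3N, DMAP, toluene, rt) returns to the route at 29.

2. Step 10.
   - The carbenoid may be diverted by attack on electron-rich ring C (five-membered closure) or on the carbonyl oxygen of the tert-butyl ester (ylide formation and loss of the ester).
   - The fallback fixes the site of closure with a halogen and uses a soft enolate instead of a carbene. It sets out from 2.
   - NBS in MeCN brominates the position para to the C3 ether, giving 6-bromo-2,3-bis(benzyloxy)benzaldehyde F2.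
   - The chemistry of steps 2 and 5–8 is repeated through the bromo nitrostyrene F3, the bromo Michael adduct F4, the bromo imide acid F5, the bromo imide tert-butyl ester F6 and the bromo half-ester acid F7.
   - Carbonyldiimidazole followed by Mg(O2CCH2CO2CH2CH=CH2)2 extends F7 to the allyl β-keto ester F8.
   - Hurtley-type arylation (CuI, 2-picolinic acid, Cs2CO3, dioxane, 70 °C) closes C4–C4a to the bicyclic β-keto ester F9. The C4 enolate shields C2 from epimerisation during this closure.
   - Pd(PPh3)4 and morpholine remove the allyl ester with decarboxylation, returning at 19.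

3. Step 12.
   - Facial selectivity of the proton transfer may be eroded by proton return from the amine bound to the enolate, and prolonged exposure of the triflate to strong base could lead to elimination and aromatisation.
   - The trans isomer recovered from the separation would be recycled in any case.
   - The fallback sets out from 21 and replaces the metal enolate quench by protonation of a neutral, purified species.
   - Enolate 22 is trapped with Me3SiCl to give the tert-butyl trimethylsilyl ketene acetal F10, which is freed from amine and lithium salts.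
   - F10 is then protonated at −78 °C in toluene by the SnCl4·BINOL complex, with the matched enantiomer of BINOL. Reagent control then adds to substrate control, and the route is rejoined at 23.

Further compounds

F1 | step 14 | (1S,2S) C3 carboxylic acid, C1 tert-butyl ester | OC(=O)C1=Cc2ccc(OCc3ccccc3)c(OCc3ccccc3)c2[C@@H](C(=O)OC(C)(C)C)[C@H]1c1ccc(OCc2ccccc2)c(OCc2ccccc2)c1
F2 | step 10 | 6-bromo-2,3-bis(benzyloxy)benzaldehyde | O=Cc1c(Br)ccc(OCc2ccccc2)c1OCc1ccccc1
F3 | step 10 | (E)-1,2-bis(benzyloxy)-4-bromo-3-(2-nitrovinyl)benzene | O=[N+]([O-])/C=C/c1c(Br)ccc(OCc2ccccc2)c1OCc1ccccc1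
F4 | step 10 | bromo analogue of 11 | O=C1OC[C@H](Cc2ccccc2)N1C(=O)[C@H](c1ccc(OCc2ccccc2)c(OCc2ccccc2)c1)[C@H](c1c(Br)ccc(OCc2ccccc2)c1OCc1ccccc1)C[N+](=O)[O-]
F5 | step 10 | bromo analogue of 12 | O=C1OC[C@H](Cc2ccccc2)N1C(=O)[C@H](c1ccc(OCc2ccccc2)c(OCc2ccccc2)c1)[C@H](c1c(Br)ccc(OCc2ccccc2)c1OCc1ccccc1)C(=O)O
F6 | step 10 | bromo analogue of 13 | O=C1OC[C@H](Cc2ccccc2)N1C(=O)[C@H](c1ccc(OCc2ccccc2)c(OCc2ccccc2)c1)[C@H](c1c(Br)ccc(OCc2ccccc2)c1OCc1ccccc1)C(=O)OC(C)(C)C
F7 | step 10 | bromo analogue of 15 | OC(=O)[C@H](c1ccc(OCc2ccccc2)c(OCc2ccccc2)c1)[C@H](c1c(Br)ccc(OCc2ccccc2)c1OCc1ccccc1)C(=O)OC(C)(C)C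
F8 | step 10 | 1-allyl 6-tert-butyl (4S,5R)-4,5-diaryl-3-oxohexanedioate (bromoaryl at C5) | C=CCOC(=O)CC(=O)[C@H](c1ccc(OCc2ccccc2)c(OCc2ccccc2)c1)[C@H](c1c(Br)ccc(OCc2ccccc2)c1OCc1ccccc1)C(=O)OC(C)(C)C
F9 | step 10 | 4-allyl 1-tert-butyl (1R,2S)-3-oxo-tetrahydronaphthalene-1,4-dicarboxylate | O=C1C(C(=O)OCC=C)c2ccc(OCc3ccccc3)c(OCc3ccccc3)c2[C@H](C(=O)OC(C)(C)C)[C@H]1c1ccc(OCc2ccccc2)c(OCc2ccccc2)c1
F10 | step 12 | tert-butyl trimethylsilyl ketene acetal of 21 | C[Si](C)(C)OC(OC(C)(C)C)=C1c2c(OCc3ccccc3)c(OCc3ccccc3)ccc2C=C(OS(=O)(=O)C(F)(F)F)[C@@H]1c1ccc(OCc2ccccc2)c(OCc2ccccc2)c1
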